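**Retrosynthetic overview**
1. Both ester C–O bonds are cut last. They are made in one double Mitsunobu esterification of a ring-carbinol-epimeric tetraol with two equivalents of the secoiridoid dialdehyde acid; the SN2 inversion sets the ring C–O stereocentre, and the 1,3-diol is masked in the flask as a phenylboronate.
2. The acid, (3S,4E)-4-formyl-3-(2-oxoethyl)hex-4-enoic acid, comes from oleuropein (saponification, then Krapcho-type decarbomethoxylation with loss of glucose); its stereocentre is from the chiral pool.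
3. The tetraol comes from an all-trans 2-methyl-3-(hydroxymethyl)-4-malonylcyclopentanone by bulky-hydride ketone reduction and LiAlH4; the CH2OH group comes from radical addition of methanol to the enone.
4. The enone stereocentre is set by a new enantioconvergent Pd-catalysed allylic alkylation of racemic 4-OBoc-2-methylcyclopent-2-enone with dimethyl malonate.
5. The only ring to build, the cyclopentane, is formed first, by Piancatelli rearrangement of 1-(furan-2-yl)ethanol.

Assumption: oleuropein (bulk olive-leaf product) is taken as a cheap commercial starting material, and the (S,S)-Trost ligand is assumed to give the (R)-alkylation product (use the (R,R)-ligand if the opposite sense is found).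

**Route**

Step 1
Reactants: 1 oleuropein
Product: 2 oleoside 11-methyl ester
Conditions: 1 M aq NaOH (4 equiv), Ar, 0 °C → rt; then HCl to pH 2–3; EtOAc wash, HP-20 resin
Reagents that add atoms: sodium hydroxide, [Na+].[OH-]
Why: Chemoselective saponification, in which the saturated C7 alkyl ester is cleaved while the C11 methyl ester (a vinylogous carbonate) and the acetal glucoside resist hydroxide, and no stereocentre is touched.

Step 2
Reactants: 2 oleoside 11-methyl ester
Product: 3 (3S,4E)-4-formyl-3-(2-oxoethyl)hex-4-enoic acid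
Conditions: NaCl (0.5 equiv, additive), DMSO/H2O, 150 °C, Ar
Reagents that add atoms: water, O
Why: Krapcho-type dealkoxycarbonylation, the same thermal cascade that converts oleuropein into oleacein in one step: acetal hydrolysis releases glucose, the hemiacetal opens to the aldehyde and a β-formyl ester that loses MeOH and CO2, and the enal settles as the conjugated E isomer while the stereocentre (S) is not involved.

Step 3
Reactants: 4 (±)-1-(furan-2-yl)ethanol
Product: 6 (±)-4-hydroxy-2-methylcyclopent-2-en-1-one, via trans-4-hydroxy-5-methylcyclopent-2-en-1-one 5 (not isolated)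
Conditions: H2O/dioxane, KH2PO4–H3PO4 (pH 4), 100 °C; then Na2HPO4 to pH 8, 100 °C
Reagents that add atoms: water, O
Why: Piancatelli rearrangement (furfuryl cation, water capture, 4π-conrotatory closure to the trans-4-hydroxy-5-methyl enone) followed by the established mild-base isomerisation to the more stable 2-methyl isomer; the product is racemic on purpose.

Step 4
Reactants: 6 (±)-4-hydroxy-2-methylcyclopent-2-en-1-one
Product: 7 (±)-tert-butyl (3-methyl-4-oxocyclopent-2-en-1-yl) carbonate
Conditions: Boc2O (1.2 equiv), DMAP (5 mol%), CH2Cl2, 0 °C → rt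
Reagents that add atoms: di-tert-butyl dicarbonate, CC(C)(C)OC(=O)OC(=O)OC(C)(C)C
Why: DMAP-catalysed O-acylation of the secondary allylic alcohol gives the allylic carbonate needed for base-free Pd ionisation; no stereocentre is set.

Step 5
Reactants: 7 (±)-tert-butyl (3-methyl-4-oxocyclopent-2-en-1-yl) carbonate; 8 dimethyl malonate (2 equiv)
Product: 9 dimethyl 2-[(1R)-3-methyl-4-oxocyclopent-2-en-1-yl]propanedioate
Conditions: [Pd(allyl)Cl]2 (2.5 mol%), (S,S)-DACH-phenyl Trost ligand (7.5 mol%), CH2Cl2, 0 °C → rt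
Reagents that add atoms: none
Why: Proposed new method: an enantioconvergent Tsuji–Trost alkylation in which Pd(0)/Trost ligand ionises both enantiomers of 7 anti to OBoc (CO2 and tert-butoxide are released and the latter deprotonates 8), the two diastereomeric acyl-substituted π-allyl cations interconvert through reversible C5 deprotonation to a Pd(0)-bound 2-methylcyclopentadienone and reprotonation by 8 with Pd changing face, and malonate attacks the allyl terminus remote from the carbonyl anti to Pd of the better-matched diastereomer (Curtin–Hammett), which sets the (R) centre that controls all later ring stereocentres; the closest known chemistry is Trost's DYKAT of γ-acyloxybutenolides and the Pd/Trost-ligand kinetic resolution of 4-OBoc-cyclopent-2-enone with O-, N- and S-nucleophiles.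

Step 6
Reactants: 9 dimethyl 2-[(1R)-3-methyl-4-oxocyclopent-2-en-1-yl]propanedioate
Product: 11 dimethyl 2-[(1R,2S,3R)-2-(hydroxymethyl)-3-methyl-4-oxocyclopentyl]propanedioate, via 3-epi keto diester 10 (not isolated)
Conditions: Ph2CO (0.3 equiv), MeOH (0.02 M), hν 350 nm, rt; then DBU (0.1 equiv), CH2Cl2, rt
Reagents that add atoms: methanol, CO
Why: Benzophenone-sensitised radical conjugate addition (Giese type) of •CH2OH to the enone β-carbon anti to the adjacent malonyl group sets the CH2OH centre trans to it, and the α-methyl centre, formed as a mixture on H-atom transfer, is equilibrated by DBU to the all-trans ketone (any lactone formed converges in step 7).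

Step 7
Reactants: 11 dimethyl 2-[(1R,2S,3R)-2-(hydroxymethyl)-3-methyl-4-oxocyclopentyl]propanedioate
Product: 13 2-[(1R,2S,3R,4S)-4-hydroxy-2-(hydroxymethyl)-3-methylcyclopentyl]propane-1,3-diol, via hydroxy diester 12 (not isolated)
Conditions: L-Selectride (2.5 equiv), THF, −78 °C; then LiAlH4 (4 equiv), −78 → 40 °C; Rochelle-salt work-up
Reagents that add atoms: none
Why: Bulky-hydride ketone reduction attacks the cyclopentanone anti to the α-methyl and β′-malonyl groups (as in PGE → PGF2α reductions) and gives the alcohol cis to the methyl group, the epimer needed for the later inversion, and LiAlH4 then reduces both malonate esters to the 1,3-diol.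

Step 8
Reactants: 13 2-[(1R,2S,3R,4S)-4-hydroxy-2-(hydroxymethyl)-3-methylcyclopentyl]propane-1,3-diol; 3 (3S,4E)-4-formyl-3-(2-oxoethyl)hex-4-enoic acid (2.6 equiv)
Product: 16 CNP0313563.1 (target diester), via diol phenylboronate 14 (not isolated), via bis-ester phenylboronate 15 (not isolated)
Conditions: PhB(OH)2 (1.05 equiv), 4 Å MS, THF, rt; then 3, PPh3 (3 equiv), DIAD (3 equiv, slow addition), 0 °C → rt; then pinacol (3 equiv), THF/H2O, rt
Reagents that add atoms: none
Why: The six-membered phenylboronate forms only on the 1,3-diol (boronic-ester transient protection), so the double Mitsunobu esterification acylates the primary CH2OH and displaces the activated secondary carbinol by carboxylate in an SN2 step with inversion, turning the cis-to-methyl alcohol into the trans (3R) ester of the target under neutral conditions that leave the aldehydes, the E-enals and the acid stereocentres alone, and pinacol transesterification then frees the diol.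

**Compound list**

1 | oleuropein | C/C=C1\[C@H](CC(=O)OCCc2ccc(O)c(O)c2)C(C(=O)OC)=CO[C@H]1O[C@@H]3O[C@H](CO)[C@@H](O)[C@H](O)[C@H]3O | starting material
2 | oleoside 11-methyl ester | C/C=C1\[C@H](CC(=O)O)C(C(=O)OC)=CO[C@H]1O[C@@H]2O[C@H](CO)[C@@H](O)[C@H](O)[C@H]2O | intermediate
3 | (3S,4E)-4-formyl-3-(2-oxoethyl)hex-4-enoic acid | C/C=C(/C=O)[C@@H](CC=O)CC(=O)O | intermediate
4 | (±)-1-(furan-2-yl)ethanol | CC(O)c1ccco1 | starting material
5 | (±)-trans-4-hydroxy-5-methylcyclopent-2-en-1-one (racemate, one enantiomer drawn; not isolated) | O=C1C=C[C@@H](O)[C@@H]1C | intermediate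
6 | (±)-4-hydroxy-2-methylcyclopent-2-en-1-one | CC1=CC(O)CC1=O | intermediate
7 | (±)-tert-butyl (3-methyl-4-oxocyclopent-2-en-1-yl) carbonate | CC1=CC(OC(=O)OC(C)(C)C)CC1=O | intermediate
8 | dimethyl malonate | COC(=O)CC(=O)OC | starting material
9 | dimethyl 2-[(1R)-3-methyl-4-oxocyclopent-2-en-1-yl]propanedioate | COC(=O)C(C(=O)OC)[C@H]1C=C(C)C(=O)C1 | intermediate
10 | dimethyl 2-[(1R,2S,3S)-2-(hydroxymethyl)-3-methyl-4-oxocyclopentyl]propanedioate (3-epimer of 11, methyl cis to CH2OH; not isolated) | OC[C@@H]1[C@H](C)C(=O)C[C@H]1C(C(=O)OC)C(=O)OC | intermediate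
11 | dimethyl 2-[(1R,2S,3R)-2-(hydroxymethyl)-3-methyl-4-oxocyclopentyl]propanedioate (all-trans) | OC[C@@H]1[C@@H](C)C(=O)C[C@H]1C(C(=O)OC)C(=O)OC | intermediate
12 | dimethyl 2-[(1R,2S,3R,4S)-4-hydroxy-2-(hydroxymethyl)-3-methylcyclopentyl]propanedioate (OH cis to methyl; not isolated) | OC[C@@H]1[C@@H](C)[C@@H](O)C[C@H]1C(C(=O)OC)C(=O)OC | intermediate
13 | 2-[(1R,2S,3R,4S)-4-hydroxy-2-(hydroxymethyl)-3-methylcyclopentyl]propane-1,3-diol | OC[C@@H]1[C@@H](C)[C@@H](O)C[C@H]1C(CO)CO | intermediate
14 | (1S,2R,3S,4R)-3-(hydroxymethyl)-2-methyl-4-(2-phenyl-1,3,2-dioxaborinan-5-yl)cyclopentan-1-ol (not isolated) | OC[C@@H]1[C@@H](C)[C@@H](O)C[C@H]1C2COB(OC2)c3ccccc3 | intermediate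
15 | [(1S,2R,3R,5R)-2-methyl-5-(2-phenyl-1,3,2-dioxaborinan-5-yl)-3-{[(3S,4E)-4-formyl-3-(2-oxoethyl)hex-4-enoyl]oxy}cyclopentyl]methyl (3S,4E)-4-formyl-3-(2-oxoethyl)hex-4-enoate (not isolated) | C/C=C(/C=O)[C@@H](CC=O)CC(=O)OC[C@@H]1[C@@H](C)[C@H](OC(=O)C[C@H](CC=O)/C(C=O)=C\C)C[C@H]1C2COB(OC2)c3ccccc3 | intermediate
16 | [(1S,2R,3R,5R)-5-(1,3-dihydroxypropan-2-yl)-2-methyl-3-{[(3S,4E)-4-formyl-3-(2-oxoethyl)hex-4-enoyl]oxy}cyclopentyl]methyl (3S,4E)-4-formyl-3-(2-oxoethyl)hex-4-enoate (CNP0313563.1) | C/C=C(/C=O)[C@@H](CC=O)CC(=O)OC[C@@H]1[C@@H](C)[C@H](OC(=O)C[C@H](CC=O)/C(C=O)=C\C)C[C@H]1C(CO)CO | target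

**Totals and risks**

Total step count: 8 (steps 1–2 acid branch, steps 3–8 core and coupling). Longest linear sequence: 6 (steps 3–8).

Three steps most likely to fail:

Step 5 (the proposed new method). The π-allyl face exchange may be slow, so the reaction may stall as a kinetic resolution, and base-induced loss of the carbonate to the dienone may compete. The fallback uses known chemistry only; it sets out from dimethyl malonate 8 and comes back at 9. Commercial (1S,4R)-cis-4-acetoxycyclopent-2-en-1-ol F1 is alkylated with the sodium salt of 8 under Pd(PPh3)4 in THF (Tsuji–Trost with net retention) to give dimethyl 2-[(1R,4S)-4-hydroxycyclopent-2-en-1-yl]propanedioate F2. Dess–Martin oxidation gives dimethyl 2-[(1R)-4-oxocyclopent-2-en-1-yl]propanedioate F3. Iodination with I2/pyridine gives dimethyl 2-[(1S)-3-iodo-4-oxocyclopent-2-en-1-yl]propanedioate F4 (same spatial arrangement; the descriptor changes because of iodine). Stille methylation (SnMe4, Pd2(dba)3, AsPh3, CuI, NMP) then gives 9.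

Step 6. The photochemical addition may suffer from enone [2+2] dimerisation, H-abstraction at the doubly activated ring C–H, or a slow chain with the α-methyl enone. The fallback sets out from 9 and comes back at 11. Copper-catalysed conjugate addition of the Tamao hydroxymethyl-anion equivalent iPrOMe2SiCH2MgCl (2.5 equiv, the first equivalent parks the malonate as its magnesium enolate; CuI 10 mol%, TMSCl, THF, −78 °C) anti to the malonyl group gives dimethyl 2-[(1S,2S,3R)-2-{[dimethyl(propan-2-yloxy)silyl]methyl}-3-methyl-4-oxocyclopentyl]propanedioate F5. Tamao–Fleming oxidation (KF, KHCO3, H2O2, THF/MeOH) and the same DBU equilibration then give 11.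

Step 8. The hindered carbinol may eliminate or react sluggishly with an aliphatic acid, the aldehyde-bearing acid may react with the betaine, and the boronate may not survive. The fallback separates inversion from acylation; it sets out from 13 and comes back at 16.
- 2,2-Dimethoxypropane/PPTS gives the acetonide (1S,2R,3S,4R)-4-(2,2-dimethyl-1,3-dioxan-5-yl)-3-(hydroxymethyl)-2-methylcyclopentan-1-ol F6.
- Mitsunobu reaction with 4-nitrobenzoic acid (PPh3, DIAD) gives, with inversion, [(1S,2R,3R,5R)-5-(2,2-dimethyl-1,3-dioxan-5-yl)-2-methyl-3-(4-nitrobenzoyloxy)cyclopentyl]methyl 4-nitrobenzoate F7.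
- K2CO3/MeOH gives the all-trans diol (1R,2R,3S,4R)-4-(2,2-dimethyl-1,3-dioxan-5-yl)-3-(hydroxymethyl)-2-methylcyclopentan-1-ol F8.
- Steglich esterification with 3 (EDC·HCl, DMAP, CH2Cl2; retention) gives the bis-ester acetonide [(1S,2R,3R,5R)-5-(2,2-dimethyl-1,3-dioxan-5-yl)-2-methyl-3-{[(3S,4E)-4-formyl-3-(2-oxoethyl)hex-4-enoyl]oxy}cyclopentyl]methyl (3S,4E)-4-formyl-3-(2-oxoethyl)hex-4-enoate F9.
- 80% aqueous AcOH at rt removes the acetonide to give 16.

**Further compounds**

F1 | step 5 | (1S,4R)-cis-4-acetoxycyclopent-2-en-1-ol | CC(=O)O[C@H]1C=C[C@@H](O)C1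
F2 | step 5 | dimethyl 2-[(1R,4S)-4-hydroxycyclopent-2-en-1-yl]propanedioate | COC(=O)C(C(=O)OC)[C@H]1C=C[C@@H](O)C1
F3 | step 5 | dimethyl 2-[(1R)-4-oxocyclopent-2-en-1-yl]propanedioate | COC(=O)C(C(=O)OC)[C@H]1C=CC(=O)C1
F4 | step 5 | dimethyl 2-[(1S)-3-iodo-4-oxocyclopent-2-en-1-yl]propanedioate | COC(=O)C(C(=O)OC)[C@H]1C=C(I)C(=O)C1
F5 | step 6 | dimethyl 2-[(1S,2S,3R)-2-{[dimethyl(propan-2-yloxy)silyl]methyl}-3-methyl-4-oxocyclopentyl]propanedioate | CC(C)O[Si](C)(C)C[C@@H]1[C@@H](C)C(=O)C[C@H]1C(C(=O)OC)C(=O)OC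
F6 | step 8 | (1S,2R,3S,4R)-4-(2,2-dimethyl-1,3-dioxan-5-yl)-3-(hydroxymethyl)-2-methylcyclopentan-1-ol | OC[C@@H]1[C@@H](C)[C@@H](O)C[C@H]1C2COC(C)(C)OC2
F7 | step 8 | [(1S,2R,3R,5R)-5-(2,2-dimethyl-1,3-dioxan-5-yl)-2-methyl-3-(4-nitrobenzoyloxy)cyclopentyl]methyl 4-nitrobenzoate | [O-][N+](=O)c1ccc(cc1)C(=O)OC[C@@H]2[C@@H](C)[C@H](OC(=O)c3ccc(cc3)[N+]([O-])=O)C[C@H]2C4COC(C)(C)OC4
F8 | step 8 | (1R,2R,3S,4R)-4-(2,2-dimethyl-1,3-dioxan-5-yl)-3-(hydroxymethyl)-2-methylcyclopentan-1-ol | OC[C@@H]1[C@@H](C)[C@H](O)C[C@H]1C2COC(C)(C)OC2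
F9 | step 8 | [(1S,2R,3R,5R)-5-(2,2-dimethyl-1,3-dioxan-5-yl)-2-methyl-3-{[(3S,4E)-4-formyl-3-(2-oxoethyl)hex-4-enoyl]oxy}cyclopentyl]methyl (3S,4E)-4-formyl-3-(2-oxoethyl)hex-4-enoate | C/C=C(/C=O)[C@@H](CC=O)CC(=O)OC[C@@H]1[C@@H](C)[C@H](OC(=O)C[C@H](CC=O)/C(C=O)=C\C)C[C@H]1C2COC(C)(C)OC2
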